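The reading time was 10 d in both flasks, later than Friday's last reading.

| setting | Friday's | south-west | north |
|---|---|---|---|
| free monomer | 1.5 M | 1.5 M | 0.80 M |
| pre-initiator | 6.7 mol% | 10 mol% | 10 mol% |
| remark | run made earlier |  |  |
| time |  | 10 d | 10 d |

Friday's run (percent of the free monomer charged)

| time / d | monomer in chains / % | free monomer / % |
|---|---|---|
| 1.04 | 1.1 | 100.2 |
| 2.08 | 1.5 | 98.1 |
| 3.00 | 4.8 | 94.9 |
| 4.00 | 8.7 | 90.5 |
| 5.00 | 14.2 | 86.4 |
| 6.00 | 17.9 | 82.5 |

(each reading ± 0.5 percentage points)

- the average divides the monomer in chains by the number of chains begun, living and dead together
- the analysis behind the earlier runs scatters by 0.5 percentage points, standard deviation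
- what may be going on: free monomer + initiator -> living end + monomer in chains; free monomer + living end -> monomer in chains + living end; 2 initiator -> spent initiator; pre-initiator -> initiator
- the earlier runs do not show the number of chains; that part of a forecast is a guess
- no earlier run changes the charge of pre-initiator; that part of a forecast is a guess

* which of the two ends with the longer chains by the average number of monomer units in a chain (chains begun, living or dead) ("neither" if they lie within 10 %) (south-west / north / neither)
* average number of monomer units in a chain (chains begun, living or dead) at the end, south-west
* average number of monomer units in a chain (chains begun, living or dead) at the end, north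

Friday's free monomer fell 2.1 percentage points between its first two readings and 3.9 points between its last two, so its loss read faster late in the run. But that run showed no chain count, so I reckoned no length, only a ratio of lengths (number-average chain lengths).

South-west and north had the same loading, so equal lengths were the zero of my scale. But a start and a growth step each take one free monomer. A start goes with [initiator] and growth with [living end], so length follows [living end]/[initiator]. [Living end] gathers from starts, which go with [free monomer]. So I reckoned length at a given time as proportional to mean [free monomer], with the loading dropping out; that part is a guess.

South-west's starting [free monomer] over north's was 1.88, the charge ratio. To reach the mean, I multiplied it by one plus the fraction left in south-west, over the same for north.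

The forecast, unlike me, named lengths: south-west, 10 against 6, since “it has more monomer per chain”.

The flasks gave south-west, 202 against 121, a ratio of 1.67.

    free monomer + initiator → living end + monomer in chains (k = 0.00130 M⁻¹ h⁻¹)
    free monomer + living end → monomer in chains + living end, rate k2*[living end]*[free monomer] (k = 1.30 M⁻¹ h⁻¹)
    2 initiator → spent initiator (k = 2.60 M⁻¹ h⁻¹)
    pre-initiator → initiator (k = 0.00630 h⁻¹)

South-west kept 52 % of its free monomer and north 77 %, so my reckoned ratio of lengths, from the charge ratio, was 1.61. The neighbouring flask was north charged with 2.0 M of free monomer, with the same loading and time. Its charge ratio against north was 2.50. With 38 % left, my reckoned ratio of lengths was 1.95, which put its length at 236 by my reckoning. Its chains averaged 245 units.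

Readings and results are calculated with made-up constants; noise was put on by code.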